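**Retrosynthetic overview**
- Feature: in pyranone ring C (O1–C2–C3–C4–C4a–C8a), C2 is a benzylic carbon held by O1 and the 4-hydroxyphenyl ring B. C3 lies α to the C4 aryl ketone and carries ring D. The C2–C3 bond is therefore cut into a carbene at C3 and a benzylic ether C–H at C2.
- Late stage: global desilylation, preceded by a Heck disconnection of the enone Cβ–ring D bond into a ring-D bromide and the silylated 2,4-dihydroxyphenyl vinyl ketone (ring E).
- Key: C2–C3 opens to the α-aryl-α-diazo ketone of a 2-(4-silyloxybenzyloxy)phenyl ketone. An enantioselective dirhodium C–H insertion closes ring C, the only ring formed; rings A, B, D and E are bought.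
- The diazo ketone comes from the deoxybenzoin by diazo transfer. The deoxybenzoin comes from a ring-A aryl Grignard reagent (4-bromoresorcinol, Mitsunobu ether with 4-silyloxybenzyl alcohol) and a ring-D Weinreb amide (2-(5-bromo-2-hydroxyphenyl)acetic acid).

Key step: step 9

**Assumption and remarks on the chemistry**
- Assumption: no close analogue secures the sense of induction of Rh2(S-PTTL)4, dirhodium tetrakis[N-phthaloyl-(S)-tert-leucinate], on this substrate. The route is written for insertion into the pro-R benzylic C–H, which gives 2R with retention. If the S-configured catalyst takes the pro-S hydrogen, Rh2(R-PTTL)4 is used and nothing else changes.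
- Remark: every phenol is carried as a triisopropylsilyl (TIPS) ether. Aryl tert-butyldimethylsilyl ethers, above all the one para to the ketone, are stripped by DBU and by carbonate bases.
- Remark: the ketone is assembled without acid and with the ring-D phenol already silylated. A free 2-hydroxybenzyl aryl ketone cyclodehydrates to a 2-arylbenzofuran under Friedel–Crafts Lewis acids, and the hydroxy acid itself lactonises.

**Route**

Step 1
Reactants: 1 4-hydroxybenzaldehyde
Product: 2 4-(triisopropylsilyloxy)benzaldehyde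
Conditions: TIPSCl, imidazole, DMF, 23 °C
Reagents that add atoms: triisopropylsilyl chloride, CC(C)[Si](Cl)(C(C)C)C(C)C
Why: Imidazole-promoted O-silylation of a phenol is standard, and the bulky silyl ether is chosen because it must later survive Grignard, amidine-base and Heck conditions.

Step 2
Reactants: 2 4-(triisopropylsilyloxy)benzaldehyde
Product: 3 [4-(triisopropylsilyloxy)phenyl]methanol
Conditions: NaBH4, THF–MeOH, 0 °C
Reagents that add atoms: none
Why: Borohydride reduction of an aromatic aldehyde is fast at 0 °C and leaves the aryl silyl ether untouched.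

Step 3
Reactants: 4 4-bromoresorcinol
Product: 5 2-bromo-5-(triisopropylsilyloxy)phenol
Conditions: TIPSCl (1.0 equiv), imidazole, CH2Cl2–DMF, −10 → 0 °C
Reagents that add atoms: triisopropylsilyl chloride, CC(C)[Si](Cl)(C(C)C)C(C)C
Why: In this sterically controlled mono-silylation the bulky chlorosilane should take the hydroxyl para to bromine, which has two free ortho positions, well before the hydroxyl flanked by bromine, and chromatography removes any regioisomer or bis-ether.

Step 4
Reactants: 5 2-bromo-5-(triisopropylsilyloxy)phenol; 3 [4-(triisopropylsilyloxy)phenyl]methanol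
Product: 6 1-bromo-4-(triisopropylsilyloxy)-2-[4-(triisopropylsilyloxy)benzyloxy]benzene
Conditions: PPh3, DIAD, THF, 0 → 23 °C
Reagents that add atoms: none
Why: In this Mitsunobu etherification the acidic ortho-bromophenol is a good pronucleophile, and the neutral medium avoids both base-induced silyl scrambling and the labile 4-silyloxybenzyl halide.

Step 5
Reactants: 7 2-(5-bromo-2-hydroxyphenyl)acetic acid
Product: 8 2-(5-bromo-2-hydroxyphenyl)-N-methoxy-N-methylacetamide
Conditions: MeNH(OMe)·HCl, EDC·HCl, N-methylmorpholine, CH2Cl2, 0 → 23 °C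
Reagents that add atoms: N,O-dimethylhydroxylamine hydrochloride, CNOC.Cl
Why: In this carbodiimide coupling to the Weinreb amide, an activated acid trapped first by the ortho phenol gives a five-membered aryl lactone that is itself an active ester opened by the amine, so both paths lead to 8.

Step 6
Reactants: 8 2-(5-bromo-2-hydroxyphenyl)-N-methoxy-N-methylacetamide
Product: 9 2-[5-bromo-2-(triisopropylsilyloxy)phenyl]-N-methoxy-N-methylacetamide
Conditions: TIPSCl, imidazole, DMF, 23 °C
Reagents that add atoms: triisopropylsilyl chloride, CC(C)[Si](Cl)(C(C)C)C(C)C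
Why: Silylating the phenol before the ketone exists rules out hemiketal and benzofuran formation later and places only unactivated, hindered C–H bonds next to the future carbene.

Step 7
Reactants: 6 1-bromo-4-(triisopropylsilyloxy)-2-[4-(triisopropylsilyloxy)benzyloxy]benzene; 9 2-[5-bromo-2-(triisopropylsilyloxy)phenyl]-N-methoxy-N-methylacetamide
Product: 11 2-[5-bromo-2-(triisopropylsilyloxy)phenyl]-1-{4-(triisopropylsilyloxy)-2-[4-(triisopropylsilyloxy)benzyloxy]phenyl}ethanone, via arylmagnesium bromide 10 (not isolated)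
Conditions: Mg turnings, LiCl, THF, 25 °C; then 9, −20 → 0 °C; aq NH4Cl
Reagents that add atoms: none
Why: In this Weinreb ketone synthesis the chelated tetrahedral adduct releases the ketone only on quench, so no second addition occurs, and the arylmagnesium species neither exchanges with the aryl bromide of 9 at this temperature nor enolises the arylacetamide as readily as an aryllithium would.

Step 8
Reactants: 11 the deoxybenzoin of step 7
Product: 12 2-[5-bromo-2-(triisopropylsilyloxy)phenyl]-2-diazo-1-{4-(triisopropylsilyloxy)-2-[4-(triisopropylsilyloxy)benzyloxy]phenyl}ethanone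
Conditions: p-ABSA, DBU, MeCN–THF (dry), 0 → 23 °C
Reagents that add atoms: 4-acetamidobenzenesulfonyl azide, CC(=O)Nc1ccc(cc1)S(=O)(=O)N=[N+]=[N-]
Why: In this Regitz diazo transfer DBU deprotonates the methylene activated by aryl and aroyl groups, the enolate attacks the terminal azide nitrogen, and the triazene collapses to diazo ketone and sulfonamide, while the TIPS ethers tolerate anhydrous DBU.

Step 9
Reactants: 12 the α-aryl-α-diazo ketone of step 8
Product: 14 (2R,3S)-trans-3-[5-bromo-2-(triisopropylsilyloxy)phenyl]-7-(triisopropylsilyloxy)-2-[4-(triisopropylsilyloxy)phenyl]chroman-4-one, via (2R,3R)-cis-chromanone 13 (not isolated)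
Conditions: Rh2(S-PTTL)4 (1 mol%), 4 Å MS, toluene, −40 → 0 °C; then Et3N (1 equiv), 23 °C
Reagents that add atoms: none
Why: The catalyst expels N2 from 12 to give a rhodium carbene at C3 bearing an aryl donor and an acyl acceptor, which engages the pro-R hydrogen of the O1–CH2–ring B group through a concerted but asynchronous, hydride-transfer-like three-centre transition state and forms C2–C3 with retention at C2. This is the known dirhodium-carboxylate-catalysed intramolecular C–H insertion of 2-alkoxyphenyl α-diazo ketones to 2,3-disubstituted chroman-4-ones, combined with the known enantioselective insertion of aryl-substituted carbenes into benzylic ether C–H bonds using phthalimido amino-acid ligands. Ring C closes as a six-membered ring by formal 1,6-insertion, because the fifth atom counted from the carbene is O1, which has no hydrogen and so blocks the usual 1,5-mode. C2 is controlled by the chiral ligand pocket, which tells the two enantiotopic benzylic hydrogens apart, whereas C3 forms kinetically cis (13) and is then set by substrate control when Et3N enolises the acidic C3–H and reprotonation relaxes to the diequatorial trans isomer 14. The step needs insertion to outrun attack of O1 on the carbene (five-membered oxonium ylide, then [1,2]-benzyl shift), Wolff rearrangement and aromatic cycloaddition; this is favoured by delocalisation of the O1 lone pair into the acyl-bearing ring A, by the double activation of the C–H bond by O1 and the 4-silyloxyphenyl ring, by the aryl donor that tempers the carbene, and by a carboxylate catalyst in cold toluene. The amine treatment is stopped once equilibrium is reached, so that E1cB cleavage of O1–C2, which would erase C2, does not start.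

Step 10
Reactants: 15 2,4-dihydroxybenzaldehyde
Product: 16 2,4-bis(triisopropylsilyloxy)benzaldehyde
Conditions: TIPSCl (2.5 equiv), imidazole, DMAP (cat.), DMF, 23 → 40 °C
Reagents that add atoms: triisopropylsilyl chloride, CC(C)[Si](Cl)(C(C)C)C(C)C
Why: In this exhaustive phenol silylation, excess reagent, DMAP and gentle warming bring the hydrogen-bonded 2-hydroxyl to completion after the free 4-hydroxyl.

Step 11
Reactants: 16 2,4-bis(triisopropylsilyloxy)benzaldehyde
Product: 17 1-[2,4-bis(triisopropylsilyloxy)phenyl]prop-2-en-1-ol (racemic)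
Conditions: CH2=CHMgBr, THF, −78 °C; aq NH4Cl at −78 °C
Reagents that add atoms: vinylmagnesium bromide, C=C[Mg]Br
Why: This Grignard 1,2-addition creates a racemic carbinol centre that step 12 erases, and the bulky silyl group with a cold quench suppresses oxygen-to-oxygen silyl migration from the ortho phenol oxygen to the new alkoxide.

Step 12
Reactants: 17 1-[2,4-bis(triisopropylsilyloxy)phenyl]prop-2-en-1-ol
Product: 18 1-[2,4-bis(triisopropylsilyloxy)phenyl]prop-2-en-1-one
Conditions: Dess–Martin periodinane, CH2Cl2, 0 → 23 °C; kept cold with BHT and used at once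
Reagents that add atoms: none
Why: Dess–Martin oxidation converts an allylic and benzylic alcohol under near-neutral conditions that spare the silyl ethers and the polymerisable enone.

Step 13
Reactants: 14 the (2R,3S)-trans-bromochromanone; 18 1-[2,4-bis(triisopropylsilyloxy)phenyl]prop-2-en-1-one
Product: 19 (2R,3S)-3-{5-[(E)-3-[2,4-bis(triisopropylsilyloxy)phenyl]-3-oxoprop-1-enyl]-2-(triisopropylsilyloxy)phenyl}-7-(triisopropylsilyloxy)-2-[4-(triisopropylsilyloxy)phenyl]chroman-4-one
Conditions: Pd(P(t-Bu)3)2 (5 mol%), Cy2NMe, BHT (cat.), 1,4-dioxane, 45 °C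
Reagents that add atoms: none
Why: In this Mizoroki–Heck reaction the unhindered aryl bromide adds oxidatively to zerovalent palladium, syn insertion at the terminal carbon of the vinyl ketone and syn β-hydride elimination give the E enone, and the hindered tertiary amine cannot add to the enone and should be too weak to open ring C.

Step 14
Reactants: 19 the pentasilylated chalcone–flavanone
Product: 20 (2R,3S)-3-{5-[(E)-3-(2,4-dihydroxyphenyl)-3-oxoprop-1-enyl]-2-hydroxyphenyl}-7-hydroxy-2-(4-hydroxyphenyl)chroman-4-one (target)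
Conditions: TBAF (6 equiv), AcOH (9 equiv), THF, 0 °C
Reagents that add atoms: none
Why: Fluoride cleaves all five aryl silyl ethers while acetic acid protonates each phenoxide as it forms, so E1cB opening of ring C, oxa-Michael closure of the 2'-hydroxychalcone and dehydrative attack of the ring-D phenol on C4 should all stay silent.

**Compound list**
1 | 4-hydroxybenzaldehyde | O=Cc1ccc(O)cc1 | starting material
2 | 4-(triisopropylsilyloxy)benzaldehyde | O=Cc1ccc(O[Si](C(C)C)(C(C)C)C(C)C)cc1 | intermediate
3 | [4-(triisopropylsilyloxy)phenyl]methanol | OCc1ccc(O[Si](C(C)C)(C(C)C)C(C)C)cc1 | intermediate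
4 | 4-bromoresorcinol | Oc1ccc(Br)c(O)c1 | starting material
5 | 2-bromo-5-(triisopropylsilyloxy)phenol | Oc1cc(O[Si](C(C)C)(C(C)C)C(C)C)ccc1Br | intermediate
6 | 1-bromo-4-(triisopropylsilyloxy)-2-[4-(triisopropylsilyloxy)benzyloxy]benzene | Brc1ccc(O[Si](C(C)C)(C(C)C)C(C)C)cc1OCc1ccc(O[Si](C(C)C)(C(C)C)C(C)C)cc1 | intermediate
7 | 2-(5-bromo-2-hydroxyphenyl)acetic acid | OC(=O)Cc1cc(Br)ccc1O | starting material
8 | 2-(5-bromo-2-hydroxyphenyl)-N-methoxy-N-methylacetamide | CON(C)C(=O)Cc1cc(Br)ccc1O | intermediate
9 | 2-[5-bromo-2-(triisopropylsilyloxy)phenyl]-N-methoxy-N-methylacetamide | CON(C)C(=O)Cc1cc(Br)ccc1O[Si](C(C)C)(C(C)C)C(C)C | intermediate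
10 | {4-(triisopropylsilyloxy)-2-[4-(triisopropylsilyloxy)benzyloxy]phenyl}magnesium bromide (not isolated) | Br[Mg]c1ccc(O[Si](C(C)C)(C(C)C)C(C)C)cc1OCc1ccc(O[Si](C(C)C)(C(C)C)C(C)C)cc1 | intermediate
11 | 2-[5-bromo-2-(triisopropylsilyloxy)phenyl]-1-{4-(triisopropylsilyloxy)-2-[4-(triisopropylsilyloxy)benzyloxy]phenyl}ethanone | O=C(Cc1cc(Br)ccc1O[Si](C(C)C)(C(C)C)C(C)C)c1ccc(O[Si](C(C)C)(C(C)C)C(C)C)cc1OCc1ccc(O[Si](C(C)C)(C(C)C)C(C)C)cc1 | intermediate
12 | 2-[5-bromo-2-(triisopropylsilyloxy)phenyl]-2-diazo-1-{4-(triisopropylsilyloxy)-2-[4-(triisopropylsilyloxy)benzyloxy]phenyl}ethanone | [N-]=[N+]=C(c1cc(Br)ccc1O[Si](C(C)C)(C(C)C)C(C)C)C(=O)c1ccc(O[Si](C(C)C)(C(C)C)C(C)C)cc1OCc1ccc(O[Si](C(C)C)(C(C)C)C(C)C)cc1 | intermediate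
13 | (2R,3R)-cis-3-[5-bromo-2-(triisopropylsilyloxy)phenyl]-7-(triisopropylsilyloxy)-2-[4-(triisopropylsilyloxy)phenyl]chroman-4-one (not isolated) | Brc1ccc(O[Si](C(C)C)(C(C)C)C(C)C)c([C@H]2C(=O)c3ccc(O[Si](C(C)C)(C(C)C)C(C)C)cc3O[C@H]2c2ccc(O[Si](C(C)C)(C(C)C)C(C)C)cc2)c1 | intermediate
14 | (2R,3S)-trans-3-[5-bromo-2-(triisopropylsilyloxy)phenyl]-7-(triisopropylsilyloxy)-2-[4-(triisopropylsilyloxy)phenyl]chroman-4-one | Brc1ccc(O[Si](C(C)C)(C(C)C)C(C)C)c([C@@H]2C(=O)c3ccc(O[Si](C(C)C)(C(C)C)C(C)C)cc3O[C@H]2c2ccc(O[Si](C(C)C)(C(C)C)C(C)C)cc2)c1 | intermediate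
15 | 2,4-dihydroxybenzaldehyde | O=Cc1ccc(O)cc1O | starting material
16 | 2,4-bis(triisopropylsilyloxy)benzaldehyde | O=Cc1ccc(O[Si](C(C)C)(C(C)C)C(C)C)cc1O[Si](C(C)C)(C(C)C)C(C)C | intermediate
17 | 1-[2,4-bis(triisopropylsilyloxy)phenyl]prop-2-en-1-ol (racemic) | C=CC(O)c1ccc(O[Si](C(C)C)(C(C)C)C(C)C)cc1O[Si](C(C)C)(C(C)C)C(C)C | intermediate
18 | 1-[2,4-bis(triisopropylsilyloxy)phenyl]prop-2-en-1-one | C=CC(=O)c1ccc(O[Si](C(C)C)(C(C)C)C(C)C)cc1O[Si](C(C)C)(C(C)C)C(C)C | intermediate
19 | (2R,3S)-3-{5-[(E)-3-[2,4-bis(triisopropylsilyloxy)phenyl]-3-oxoprop-1-enyl]-2-(triisopropylsilyloxy)phenyl}-7-(triisopropylsilyloxy)-2-[4-(triisopropylsilyloxy)phenyl]chroman-4-one | O=C(/C=C/c1ccc(O[Si](C(C)C)(C(C)C)C(C)C)c([C@@H]2C(=O)c3ccc(O[Si](C(C)C)(C(C)C)C(C)C)cc3O[C@H]2c2ccc(O[Si](C(C)C)(C(C)C)C(C)C)cc2)c1)c1ccc(O[Si](C(C)C)(C(C)C)C(C)C)cc1O[Si](C(C)C)(C(C)C)C(C)C | intermediate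
20 | (2R,3S)-3-{5-[(E)-3-(2,4-dihydroxyphenyl)-3-oxoprop-1-enyl]-2-hydroxyphenyl}-7-hydroxy-2-(4-hydroxyphenyl)chroman-4-one | O=C(/C=C/c1ccc(O)c([C@@H]2C(=O)c3ccc(O)cc3O[C@H]2c2ccc(O)cc2)c1)c1ccc(O)cc1O | target

**Step count**
Total step count: 14.
Longest linear sequence: 8 steps (steps 1, 2, 4, 7, 8, 9, 13 and 14, from 4-hydroxybenzaldehyde).

**Three steps most likely to fail**

1. Step 9.
   - Risk: O1 may add to the carbene faster than the C–H bond reacts, after which the ylide passes on its well-stabilised benzyl group by [1,2]-shift. A more stepwise hydride transfer could also blur the discrimination between the two benzylic hydrogens.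
   - Fallback: sets out from 11 and 2 and returns at 14.
   - The 4-silyloxybenzyl ether of 11 is cleaved with BCl3 and pentamethylbenzene in CH2Cl2 at −78 °C. This gives 2-[5-bromo-2-(triisopropylsilyloxy)phenyl]-1-[2-hydroxy-4-(triisopropylsilyloxy)phenyl]ethanone F1.
   - Knoevenagel condensation of F1 with aldehyde 2 (piperidine and AcOH, toluene, 4 Å MS, 80 °C) is followed by spontaneous intramolecular oxa-Michael closure, the classical entry to 2,3-diarylchroman-4-ones. This gives the racemic trans-chromanone F2.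
   - Preparative HPLC on a chiral stationary phase then delivers 14.

2. Step 13.
   - Risk: the vinyl ketone may polymerise faster than it couples. The warm amine medium may also slowly open ring C at O1–C2 and so erode the enantiopurity.
   - Fallback: sets out from 14 and returns at 19, without any base.
   - Stille coupling of 14 with tributyl(vinyl)stannane (Pd(PPh3)4, toluene, 100 °C) gives (2R,3S)-3-[5-ethenyl-2-(triisopropylsilyloxy)phenyl]-7-(triisopropylsilyloxy)-2-[4-(triisopropylsilyloxy)phenyl]chroman-4-one F3.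
   - Olefin cross-metathesis of F3 with 18 (second-generation Hoveyda–Grubbs catalyst, CH2Cl2, 40 °C) forms the E enone 19.

3. Step 8.
   - Risk: the enolate, which carries ortho substituents on both aryl groups, may attack the sulfonyl azide only slowly. DBU may meanwhile strip the silyl ether para to the ketone.
   - Fallback: sets out from 11 and returns at 12 by deacylative diazo transfer.
   - The lithium enolate of 11 (LiN(SiMe3)2, THF, −78 °C) is C-acylated with 2,2,2-trifluoroethyl trifluoroacetate. This gives 2-[5-bromo-2-(triisopropylsilyloxy)phenyl]-4,4,4-trifluoro-1-{4-(triisopropylsilyloxy)-2-[4-(triisopropylsilyloxy)benzyloxy]phenyl}butane-1,3-dione F4.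
   - F4 is acidic enough to undergo diazo transfer with methanesulfonyl azide and only Et3N in MeCN. It loses the trifluoroacetyl group in the process and gives 12.

**Further compounds**
F1 | step 9 | 2-[5-bromo-2-(triisopropylsilyloxy)phenyl]-1-[2-hydroxy-4-(triisopropylsilyloxy)phenyl]ethanone | O=C(Cc1cc(Br)ccc1O[Si](C(C)C)(C(C)C)C(C)C)c1ccc(O[Si](C(C)C)(C(C)C)C(C)C)cc1O
F2 | step 9 | racemic trans-3-[5-bromo-2-(triisopropylsilyloxy)phenyl]-7-(triisopropylsilyloxy)-2-[4-(triisopropylsilyloxy)phenyl]chroman-4-one (both enantiomers) | Brc1ccc(O[Si](C(C)C)(C(C)C)C(C)C)c([C@@H]2C(=O)c3ccc(O[Si](C(C)C)(C(C)C)C(C)C)cc3O[C@H]2c2ccc(O[Si](C(C)C)(C(C)C)C(C)C)cc2)c1.Brc1ccc(O[Si](C(C)C)(C(C)C)C(C)C)c([C@H]2C(=O)c3ccc(O[Si](C(C)C)(C(C)C)C(C)C)cc3O[C@@H]2c2ccc(O[Si](C(C)C)(C(C)C)C(C)C)cc2)c1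
F3 | step 13 | (2R,3S)-3-[5-ethenyl-2-(triisopropylsilyloxy)phenyl]-7-(triisopropylsilyloxy)-2-[4-(triisopropylsilyloxy)phenyl]chroman-4-one | C=Cc1ccc(O[Si](C(C)C)(C(C)C)C(C)C)c([C@@H]2C(=O)c3ccc(O[Si](C(C)C)(C(C)C)C(C)C)cc3O[C@H]2c2ccc(O[Si](C(C)C)(C(C)C)C(C)C)cc2)c1
F4 | step 8 | 2-[5-bromo-2-(triisopropylsilyloxy)phenyl]-4,4,4-trifluoro-1-{4-(triisopropylsilyloxy)-2-[4-(triisopropylsilyloxy)benzyloxy]phenyl}butane-1,3-dione (racemic, largely enolised) | O=C(C(C(=O)C(F)(F)F)c1cc(Br)ccc1O[Si](C(C)C)(C(C)C)C(C)C)c1ccc(O[Si](C(C)C)(C(C)C)C(C)C)cc1OCc1ccc(O[Si](C(C)C)(C(C)C)C(C)C)cc1
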